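The plan disconnects the C1–C10a bond of the cross-conjugated dienone ring A. The C1 and C9 ketones stand in a 1,4-relationship through C10a–C10 in ring B, and C4a=C10a is the dehydration product of a quinol: the retron of an intramolecular Stetter reaction on a dearomatised naphthoquinone followed by β-elimination. In one operation a carbene catalyst converts a lactol-masked enal into an acyl anion that closes ring A on the quinol enone, creates the C9-keto/C10-methylene array and, after loss of water, the dienone. The precursor is a 7-methoxyjuglone-derived p-quinol bearing a 2,5-dihydrofuran-2-ol that carries C1–C4 of ring A.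

Key step: step 6

Remark (numbering): phenanthrene locants are used; ring A = C1–C4, C4a, C10a; ring B = C4a, C4b, C8a, C9, C10, C10a; ring C = C4b, C5–C8, C8a; the oxazolidine oxygen sits on C4 and the nitrogen on C3.
Remark (chemistry): the target is taken in the tautomeric form drawn (C9 ketone chelated by the C8 phenol, C10 a methylene); this form and its 9-phenanthrol tautomer are expected to interconvert, and the key step delivers the drawn form directly.
Remark (stereochemistry): nothing before step 7 is enantioselective; the quaternary C4 centre is secured by resolution in step 7 and the aminal centre is set last under thermodynamic control.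

Step 1
Reactants: 1 methyl (E)-3-methoxybut-2-enoate; 2 p-benzoquinone
Product: 5 5-hydroxy-7-methoxynaphthalene-1,4-dione (7-methoxyjuglone), via Brassard diene 3 (not isolated), via silyloxynaphthalenediol 4 (not isolated)
Conditions: LiN(i-Pr)2, THF, −78 °C, then Me3SiCl; then 2 (2.2 equiv), CH2Cl2, −30 → 23 °C; 1 M HCl work-up
Reagents that add atoms: none
Why: O-Silylation of the lithium dienolate of 1 gives Brassard's diene, which undergoes a Diels–Alder reaction with benzoquinone, loses methanol to aromatise and is oxidised by the second equivalent of quinone, so that the ketene-acetal carbon ends as the peri hydroxyl (C5) and the enol-ether carbon as the C7 methoxy (Brassard naphthoquinone synthesis).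

Step 2
Reactants: 6 dimethyl squarate
Product: 7 rac-4-hydroxy-2,3-dimethoxy-4-methylcyclobut-2-en-1-one
Conditions: MeLi (1.05 equiv), THF, −78 °C; then H2O
Reagents that add atoms: methyllithium, [Li]C
Why: 1,2-Addition of MeLi to one of the two equivalent vinylogous-ester carbonyls at −78 °C should stop at the mono-adduct; the carbinol centre is racemic and is planarised in step 3.

Step 3
Reactants: 7 rac-4-hydroxy-2,3-dimethoxy-4-methylcyclobut-2-en-1-one
Product: 8 rac-3,4-dimethoxy-5-methylfuran-2(5H)-one
Conditions: p-xylene, 140 °C
Reagents that add atoms: none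
Why: Thermal 4π-electrocyclic ring opening of the strained 4-hydroxycyclobutenone gives a hydroxyvinylketene that is trapped by its own hydroxyl and tautomerises to the conjugated butenolide (Moore-type cyclobutenone-to-furanone rearrangement).

Step 4
Reactants: 8 rac-3,4-dimethoxy-5-methylfuran-2(5H)-one; 5 7-methoxyjuglone
Product: 9 4,8-dihydroxy-6-methoxy-4-(3,4-dimethoxy-2-methyl-5-oxo-2,5-dihydrofuran-2-yl)naphthalen-1(4H)-one (racemic diastereomer mixture)
Conditions: 8, LiN(SiMe3)2 (1.1 equiv), THF, −78 °C; added to 5 + LiN(SiMe3)2 (1.0 equiv), THF, −78 °C; AcOH quench at −78 °C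
Reagents that add atoms: none
Why: Vinylogous aldol addition, in which the lithium 2-furanolate of 8 reacts at its γ-carbon (the α-carbon is blocked by OMe) with the C1 carbonyl of 5, the C4 carbonyl being deactivated as a vinylogous carboxylate by the peri lithium phenoxide; the two new centres form without control, the carbinol being erased in step 6 and the quaternary centre resolved in step 7.

Step 5
Reactants: 9 aldol adduct
Product: 10 4,8-dihydroxy-4-(5-hydroxy-3,4-dimethoxy-2-methyl-2,5-dihydrofuran-2-yl)-6-methoxynaphthalen-1(4H)-one (lactol; stereoisomer mixture)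
Conditions: i-Bu2AlH (3.3 equiv), CH2Cl2, −78 °C; MeOH, then aqueous KNaC4H4O6
Reagents that add atoms: none
Why: Partial reduction of the γ-lactone to the lactol by i-Bu2AlH at −78 °C through a stable aluminium hemiacetal; the enone ketone is expected to survive because it is held as the electron-rich six-membered aluminium chelate of the peri phenoxide, and the anomeric centre formed is lost in step 6.

Step 6
Reactants: 10 lactol
Product: 13 rac-4,8-dihydroxy-2,3,6-trimethoxy-4-methylphenanthrene-1,9(4H,10H)-dione, via open-chain hydroxy enal 11 (not isolated), via Stetter ketol 12 (not isolated)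
Conditions: 2-(pentafluorophenyl)-6,7-dihydro-5H-pyrrolo[2,1-c][1,2,4]triazol-2-ium tetrafluoroborate (20 mol %), i-Pr2NEt (1 equiv), toluene/THF, 23 °C; then DBU (3 equiv), 45 °C
Reagents that add atoms: none
Why: Under base the lactol 10 opens to the (Z)-γ-hydroxy enal 11, whose formyl group adds the triazolylidene to give a Breslow intermediate (acyl anion equivalent at C1); this attacks C10a, the β-carbon of the quinol enone, and release of the carbene leaves ketol 12, from which DBU removes water by E1cB (C10a–H is α to the new ketone, the C4a hydroxyl is β) to give the C4a=C10a double bond. The closest known reaction type is the carbene-catalysed intramolecular Stetter reaction on 4-oxygenated cyclohexa-2,5-dienones, here followed by a β-elimination as in an aldol condensation. Ring A closes in a 6-exo-trig mode, the C10=C10a bond being exocyclic to the forming ring. The only new stereocentre, C10a in 12, is set by the tether on C4a and is erased by the elimination together with C4a, while C4 is untouched. The step needs acyl rather than homoenolate reactivity of the enal, which is secured because attack through C3 would close a four-membered ring at a fully substituted carbon. It also needs loss of the C4a rather than the C4 hydroxyl, which is secured because only the former is β to a ketone.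

Step 7
Reactants: 13 rac-4,8-dihydroxy-2,3,6-trimethoxy-4-methylphenanthrene-1,9(4H,10H)-dione
Product: 14 (4R)-4,8-dihydroxy-2,3,6-trimethoxy-4-methylphenanthrene-1,9(4H,10H)-dione
Conditions: preparative HPLC on cellulose tris(3,5-dimethylphenylcarbamate), hexane/i-PrOH
Reagents that add atoms: none
Why: Resolution of the racemate by chromatography on a chiral stationary phase; the quaternary carbinol has no racemisation pathway under neutral conditions, and the (4R) enantiomer is to be identified by ECD or X-ray correlation.

Step 8
Reactants: 14 (4R)-quinol; 15 4,4-diethoxybutan-1-amine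
Product: 19 target CNP0528850.1 (4R; aminal carbon S), via vinylogous amide 16 (not isolated), via amino aldehyde 17 (not isolated), via cyclic hemiaminal 18 (not isolated)
Conditions: 15 (1.5 equiv), EtOH, 23 °C; then 1 M HCl (aq), THF, 23 °C
Reagents that add atoms: none
Why: Addition–elimination of the primary amine at C3 (vinylogous ester to vinylogous amide), then acid unmasks the aldehyde, which condenses with the N–H to an N-acyliminium-type ion that the C4 hydroxyl captures in a 5-exo closure; the aminal centre equilibrates through ring opening in acid and should settle as the cis-fused bicycle with the C4 methyl on the convex face, that is aminal H syn to methyl (S).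

Compound list
1 | methyl (E)-3-methoxybut-2-enoate | CO/C(C)=C/C(=O)OC | starting material
2 | p-benzoquinone | O=C1C=CC(=O)C=C1 | starting material
3 | 1,3-dimethoxy-1-(trimethylsilyloxy)buta-1,3-diene (Brassard's diene; C1=C2 geometry not defined) | COC(=C)C=C(OC)O[Si](C)(C)C | intermediate
4 | 7-methoxy-5-(trimethylsilyloxy)naphthalene-1,4-diol | COc1cc(O[Si](C)(C)C)c2c(O)ccc(O)c2c1 | intermediate
5 | 5-hydroxy-7-methoxynaphthalene-1,4-dione (7-methoxyjuglone) | O=C1C=CC(=O)c2c(O)cc(OC)cc12 | intermediate
6 | 3,4-dimethoxycyclobut-3-ene-1,2-dione (dimethyl squarate) | COC1=C(OC)C(=O)C1=O | starting material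
7 | rac-4-hydroxy-2,3-dimethoxy-4-methylcyclobut-2-en-1-one | COC1=C(OC)C(C)(O)C1=O | intermediate
8 | rac-3,4-dimethoxy-5-methylfuran-2(5H)-one | COC1=C(OC)C(C)OC1=O | intermediate
9 | 4,8-dihydroxy-6-methoxy-4-(3,4-dimethoxy-2-methyl-5-oxo-2,5-dihydrofuran-2-yl)naphthalen-1(4H)-one, racemic, both relative configurations | COC1=C(OC)C(C)(OC1=O)C1(O)C=CC(=O)c2c(O)cc(OC)cc21 | intermediate
10 | 4,8-dihydroxy-4-(5-hydroxy-3,4-dimethoxy-2-methyl-2,5-dihydrofuran-2-yl)-6-methoxynaphthalen-1(4H)-one, lactol, stereoisomer mixture | COC1=C(OC)C(C)(OC1O)C1(O)C=CC(=O)c2c(O)cc(OC)cc21 | intermediate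
11 | (2Z)-4-(1,5-dihydroxy-7-methoxy-4-oxo-1,4-dihydronaphthalen-1-yl)-4-hydroxy-2,3-dimethoxypent-2-enal, stereoisomer mixture | O=C/C(OC)=C(OC)\C(C)(O)C1(O)C=CC(=O)c2c(O)cc(OC)cc21 | intermediate
12 | 4,4a,8-trihydroxy-2,3,6-trimethoxy-4-methyl-4a,10a-dihydrophenanthrene-1,9(4H,10H)-dione, stereoisomer mixture | COC1=C(OC)C(C)(O)C2(O)C(CC(=O)c3c(O)cc(OC)cc32)C1=O | intermediate
13 | rac-4,8-dihydroxy-2,3,6-trimethoxy-4-methylphenanthrene-1,9(4H,10H)-dione | COC1=C(OC)C(C)(O)C2=C(CC(=O)c3c(O)cc(OC)cc32)C1=O | intermediate
14 | (4R)-4,8-dihydroxy-2,3,6-trimethoxy-4-methylphenanthrene-1,9(4H,10H)-dione | COC1=C(OC)[C@](C)(O)C2=C(CC(=O)c3c(O)cc(OC)cc32)C1=O | intermediate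
15 | 4,4-diethoxybutan-1-amine | CCOC(CCCN)OCC | starting material
16 | (4R)-3-[(4,4-diethoxybutyl)amino]-4,8-dihydroxy-2,6-dimethoxy-4-methylphenanthrene-1,9(4H,10H)-dione | COC1=C(NCCCC(OCC)OCC)[C@](C)(O)C2=C(CC(=O)c3c(O)cc(OC)cc32)C1=O | intermediate
17 | 4-{[(4R)-4,8-dihydroxy-2,6-dimethoxy-4-methyl-1,9-dioxo-1,4,9,10-tetrahydrophenanthren-3-yl]amino}butanal | COC1=C(NCCCC=O)[C@](C)(O)C2=C(CC(=O)c3c(O)cc(OC)cc32)C1=O | intermediate
18 | (4R)-4,8-dihydroxy-3-(2-hydroxypyrrolidin-1-yl)-2,6-dimethoxy-4-methylphenanthrene-1,9(4H,10H)-dione, both configurations at the pyrrolidine carbinol | COC1=C(N2CCCC2O)[C@](C)(O)C2=C(CC(=O)c3c(O)cc(OC)cc32)C1=O | intermediate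
19 | CNP0528850.1: 8-hydroxy-2,6-dimethoxy-4-methylphenanthrene-1,9(4H,10H)-dione with pyrrolidine N1 on C3 and pyrrolidine C2 on the C4 oxygen (fused oxazolidine); C4 R, aminal carbon S | COC1=C2N3CCC[C@@H]3O[C@]2(C)C2=C(CC(=O)c3c(O)cc(OC)cc32)C1=O | target

Total step count: 8 (including the resolution). Longest linear sequence: 7 steps (6 to 19, steps 2–8).

Steps most likely to fail

Step 6. The carbene may be diverted instead of closing ring A: the lactol may not open, the enal may react as a homoenolate and relactonise, or the quinol may undergo base-induced retro-aldol cleavage before elimination. The fallback replaces the polar acyl anion by an acyl radical. It sets out from 10 and returns at 13. Irradiation of 10 at 390 nm in MeCN with (n-Bu4N)4W10O32 (2 mol %) should abstract the formyl hydrogen of 11 (or the acetal hydrogen of 10). The nucleophilic radical should add 6-exo to C10a of the enone, and back hydrogen transfer should give ketol 12 (directly, or after opening of the bridged hemiketal). DBU then dehydrates 12 to 13. This is decatungstate-photocatalysed hydroacylation of an electron-poor alkene and makes no compound outside the list (F0).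

Step 5. Hydride delivery may not discriminate, so that the C1 ketone of the naphthalenone is reduced along with the lactone. The fallback accepts this and corrects the oxidation level afterwards. It sets out from 9 and returns at 10. Excess i-Bu2AlH (6 equiv, −78 → −40 °C) should reduce both carbonyls to 4-(5-hydroxy-3,4-dimethoxy-2-methyl-2,5-dihydrofuran-2-yl)-6-methoxy-1,4-dihydronaphthalene-1,4,8-triol F1. MnO2 (CH2Cl2, 0 °C) should then re-oxidise the doubly activated benzylic, allylic carbinol to give 10. Any lactol that is over-oxidised returns as 9 and can be recycled.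

Step 4. Electron transfer from the electron-rich furanolate to the quinone, conjugate addition at C2/C3, or retro-aldol reversal of the congested adduct may compete with 1,2-addition. The fallback changes the nucleophile from a lithium dienolate to a neutral silyl dienol ether. It sets out from 8 (with 5) and returns at 9. t-BuMe2SiOTf/Et3N should convert 8 into 2-(tert-butyldimethylsilyloxy)-3,4-dimethoxy-5-methylfuran F2. A vinylogous Mukaiyama aldol with 5, catalysed by (n-Bu4N)(Ph3SiF2) in THF at −78 °C, should give 4-(tert-butyldimethylsilyloxy)-8-hydroxy-6-methoxy-4-(3,4-dimethoxy-2-methyl-5-oxo-2,5-dihydrofuran-2-yl)naphthalen-1(4H)-one F3, in which the aldolate is trapped as its silyl ether. 1 M HCl in THF then gives 9.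

Further compounds
F0 | step 6 | none | none
F1 | step 5 | 4-(5-hydroxy-3,4-dimethoxy-2-methyl-2,5-dihydrofuran-2-yl)-6-methoxy-1,4-dihydronaphthalene-1,4,8-triol, stereoisomer mixture | COC1=C(OC)C(C)(OC1O)C1(O)C=CC(O)c2c(O)cc(OC)cc21
F2 | step 4 | 2-(tert-butyldimethylsilyloxy)-3,4-dimethoxy-5-methylfuran | COc1c(OC)c(C)oc1O[Si](C)(C)C(C)(C)C
F3 | step 4 | 4-(tert-butyldimethylsilyloxy)-8-hydroxy-6-methoxy-4-(3,4-dimethoxy-2-methyl-5-oxo-2,5-dihydrofuran-2-yl)naphthalen-1(4H)-one, racemic diastereomer mixture | COC1=C(OC)C(C)(OC1=O)C1(O[Si](C)(C)C(C)(C)C)C=CC(=O)c2c(O)cc(OC)cc21
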